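Minutes are the unit here, and I rank what happens by how many each step takes.

| setting | violet | green | midnight | dawn | summer | spring |
|---|---|---|---|---|---|---|
| D | 0.056 M | 0.028 M | 0.056 M (fed, over 12 min) | 0.056 M | 0.056 M | 0.056 M (fed, over 50 min) |
| G | 0.0588 M | 0.0588 M | 0.0588 M | 0.0588 M | 0.0588 M (fed, over 50 min) | 0.0588 M |
| remark | run made earlier | run made earlier | all else is in the flask from the start; the feed brings no volume worth counting | everything together at the start | all else is in the flask from the start; the feed brings no volume worth counting | all else is in the flask from the start; the feed brings no volume worth counting |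
| time |  |  | 1.0 h | 1.0 h | 1.0 h | 1.0 h |

| run | time / min | J / % | X / % | D / % |
|---|---|---|---|---|
| violet | 8.00 | 7.7 | 21.5 | 26.4 |
| violet | 20.0 | 22.7 | 34.0 | 3.6 |
| violet | 40.0 | 38.0 | 38.1 | 0 |
| violet | 60.0 | 45.0 | 39.1 | 0 |
| green | 2.50 | 1.4 | 5.9 | 67.0 |
| green | 6.00 | 4.8 | 18.2 | 37.7 |
| green | 12.0 | 13.5 | 31.4 | 14.1 |
| green | 20.0 | 22.6 | 40.1 | 3.3 |

(standard deviation of a reading: 0.3 percentage points)



* the flask that comes out highest in amount of J, in percent of the D charged, or "all alike" when all lie within 1.5 percentage points (midnight / dawn / summer / spring / all alike)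
* J at the end, in percent of the D charged, midnight
* J at the end, in percent of the D charged, dawn
* J at the end, in percent of the D charged, summer
* J at the end, in percent of the D charged, spring

The first rung I can read is D. In green it falls from 67.0% to 14.1% between 2.50 min and 12.0 min, which reads as a first-order constant 0.164 min⁻¹, a life 6.10 min. Violet, with twice the D, reads 6.01 min.

X comes next. In violet it gains 4.1 percentage points up to 40.0 min and then 1 point up to 60.0 min, although 23.9% of the charge is still unseen at 40.0 min.

J is the last rung I read. Over equal steps in violet it gains 15 points, then 7 points. The ratio of those gains gives what I call the J clock, the first-order constant of an unseen intermediate going to J, 0.0391 min⁻¹. Its life of 25.6 min is longer than that of D, so this is the rate-limiting step for J.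

The clock splits violet's final gap: 5.90% is still on its way to J, which makes a pool of 50.9%.

Now I follow one molecule. It enters, waits 6.10 min, then runs on the clock until 1.0 h. Averaged over the feed, the share of the pool unfinished is 12.2% for dawn, 15.5% for midnight and 37.7% for spring. Summer feeds G, which no earlier run does, so I leave its share open.

Dawn repeats violet at 45.0%. To pass it, midnight needs 2.4 points more pool and spring 21 points. Violet makes 21.5% of X by 8.00 min, more than midnight needs, and midnight's D comes on average 6.00 min late, so I put midnight ahead of dawn and, with summer left open, name it first as my own judgement.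

The forecast also names midnight, with 51% there, 45% for dawn, 49% for summer and 40% for spring, holding that “G perishes by itself”.

Midnight comes out highest at 52.5%, against 44.9% for dawn, 47.5% for summer and 44.2% for spring.

    D → Z (k = 0.00264 s⁻¹)
    G → L (k = 0.0209 s⁻¹)
    Z + L → X (k = 0.0617 L mol⁻¹ s⁻¹)
    2 L → E (k = 0.0389 L mol⁻¹ s⁻¹)
    D + Z → Q (k = 0.00934 L mol⁻¹ s⁻¹)
    Z → J (k = 5.98 × 10⁻⁴ s⁻¹)

Midnight ends with X at 26.5% against dawn's 38.7%, and with Z at 10.7%. At 10.0 h, ten times the asked time, midnight's J stands at 62.8%, so 16.4% of its pool stood unfinished at 1.0 h, where the clock gave 15.5%. Spring's J stands at 75.2% at 10.0 h, so its unfinished share at 1.0 h was 41.2%, where the clock gave 37.7%.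

Readings and results were generated by integration from invented constants, noise included.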